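**Plan**
1. Cuts, in retrosynthetic order: the O5 isobutyrate and O8 angelate; the C4–OH bond (back to the 4α,5β-epoxide, then to the (E)-C4=C5 alkene); the lactone C12–O6 bond and the C12 oxidation (back to an isopropenyl group on C7 and a protected O6); the C8–O bond; last, the ten-membered ring.
2. Enabling feature: in the carbocycle C1–C10 the C9 ketone lies 1,6 to C4, and C5, next to C4, carries oxygen. The array O=C9···C4–C5–O is what a Grob fragmentation leaves when the shared C4–C9 bond of a decalin breaks (ring A C4–C5–C6–C7–C8–C9, ring B C4–C3–C2–C1–C10–C9).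
3. Forward order: ring A is the ring of (R)-carvone, whose carbonyl carbon becomes C5. The chain C3–C2–C1–C10–C14 is added to that carbonyl and moved to C4 by a semipinacol shift. Ring B closes at C9–C10 and C4–C9 breaks in the same flask, giving the ten-membered ring. The γ-lactone closes three steps from the end.
4. Stereochemistry: C7 comes from carvone. C5, C6 and the transient C4 centre are set on the carvone chair, all equatorial, and the antiperiplanar fragmentation converts them into the E-alkene. C10 follows from the chair closure of ring B, C8 and C5 from attack on the outer face of the ten-membered ring, and C4 from inversion in the epoxide opening.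

Key step: step 13

Convention: germacrane numbering is used for every intermediate (C14 = methyl on C10, C15 = methyl on C4, C11–C13 = isopropenyl/acrylate carbons); β is the ring face that carries C11 on C7, α the face that carries O6.
Assumption: the open 4-hydroxy-9-ketone drawn for the target is taken as its stable form. Compounds 13–16 are carried as C10 epimer mixtures, which is harmless because the centre is erased on C–I reduction, so C10 is left undefined in their SMILES.

**Step 1**
Reactants: 1 5-chloropentan-2-one
Product: 2 2-(3-chloropropyl)-2-methyl-1,3-dioxolane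
Conditions: HOCH2CH2OH, p-TsOH (cat.), toluene, Dean–Stark reflux
Reagents that add atoms: ethylene glycol, OCCO
Why: Acid-catalysed ketalisation with azeotropic removal of water masks the ketone so that the chloride can be turned into a Grignard reagent.

**Step 2**
Reactants: 2 2-(3-chloropropyl)-2-methyl-1,3-dioxolane; 3 (R)-(−)-carvone
Product: 5 (1R,5R)-2-methyl-1-[3-(2-methyl-1,3-dioxolan-2-yl)propyl]-5-(prop-1-en-2-yl)cyclohex-2-en-1-ol (5β-OH and 5α-chain), via Grignard reagent 4 (not isolated)
Conditions: Mg, BrCH2CH2Br (cat.), THF, reflux; then 3, THF, −30 → 0 °C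
Reagents that add atoms: none
Why: Grignard 1,2-addition to the enone; as with hydride and alkyl-metal additions to carvone, the nucleophile should enter axially, anti to the equatorial isopropenyl group, so the chain ends up trans and the C5 hydroxyl cis to it (the minor epimer is removable by chromatography).

**Step 3**
Reactants: 5 tertiary allylic alcohol
Product: 6 4β,9β-epoxy alcohol (epoxide cis to the 5β-hydroxyl)
Conditions: VO(acac)2 (cat.), t-BuOOH, toluene, 0 °C → rt
Reagents that add atoms: tert-butyl hydroperoxide, CC(C)(C)OO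
Why: Hydroxyl-directed vanadium-catalysed (Sharpless–Michaelson) epoxidation delivers oxygen to C4=C9 on the face of the C5 hydroxyl and leaves the undirected isopropenyl group untouched.

**Step 4**
Reactants: 6 epoxy alcohol
Product: 7 5-oxo-9β-triethylsilyloxy cyclohexane with quaternary C4 (4α-chain equatorial and 4β-methyl axial)
Conditions: TESOTf, 2,6-lutidine, CH2Cl2, −78 → −20 °C
Reagents that add atoms: triethylsilyl triflate, CC[Si](CC)(CC)OS(=O)(=O)C(F)(F)F
Why: Silyl-triflate-promoted semipinacol rearrangement of a 2,3-epoxy alcohol (Suzuki–Tsuchihashi type): the tertiary C4–O bond ionises and the pseudoaxial chain on C5, the only group antiperiplanar to it, shifts to C4 with inversion, which fixes the quaternary centre stereospecifically while the released O9 is capped as its TES ether.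

**Step 5**
Reactants: 7 β-silyloxy ketone
Product: 8 6α-hydroxy ketone
Conditions: KHMDS, THF, −78 °C; then 2-(phenylsulfonyl)-3-phenyloxaziridine
Reagents that add atoms: 2-(phenylsulfonyl)-3-phenyloxaziridine, O=S(=O)(c1ccccc1)N1OC1c1ccccc1
Why: Davis oxidation of the only possible enolate (C4 is quaternary); the oxaziridine should approach C6 anti to the neighbouring isopropenyl group and to the axial C4 methyl, giving the equatorial 6α-alcohol, which is also the thermodynamically preferred epimer.

**Step 6**
Reactants: 8 6α-hydroxy ketone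
Product: 9 6α-tert-butyldimethylsilyloxy ketone
Conditions: TBSOTf, 2,6-lutidine, CH2Cl2, 0 °C
Reagents that add atoms: tert-butyldimethylsilyl triflate, CC(C)(C)[Si](C)(C)OS(=O)(=O)C(F)(F)F
Why: Silyl triflate silylation protects O6 with a group that outlasts the TES ether and the ketal under the later acid treatment and stops O6–H from quenching the C10 carbanion.

**Step 7**
Reactants: 9 silyloxy ketone
Product: 10 5β-alcohol (equatorial and trans to O6)
Conditions: NaBH4, MeOH–THF, −20 → 0 °C
Reagents that add atoms: none
Why: Borohydride reduction of a cyclohexanone flanked by an axial α-methyl group: hydride should arrive on the axial trajectory opposite that methyl (α-face) and give the equatorial 5β-alcohol, the low temperature guarding against O6→O5 silyl migration.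

**Step 8**
Reactants: 10 5β-alcohol
Product: 11 5β-mesylate
Conditions: MsCl, Et3N, CH2Cl2, 0 °C
Reagents that add atoms: methanesulfonyl chloride, CS(=O)(=O)Cl
Why: Mesylation through sulfene reaches even this hindered carbinol and installs the equatorial nucleofuge with retention at C5.

**Step 9**
Reactants: 11 mesylate
Product: 12 9β-hydroxy methyl ketone (side-chain C10 ketone freed and O6-TBS kept)
Conditions: 1 M HCl, THF, 0 °C → rt
Reagents that add atoms: water, O
Why: Acid hydrolysis removes the dioxolane and the TES ether while the hindered secondary TBS ether and the neopentyl-type mesylate persist; acid is chosen because a C9 alkoxide would set off a premature Wharton-type fragmentation.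

**Step 10**
Reactants: 12 hydroxy ketone
Product: 13 9β,10-diol (C10 epimers)
Conditions: NaBH4, CeCl3·7H2O, MeOH, −40 °C
Reagents that add atoms: none
Why: Luche-type borohydride reduction of the methyl ketone in a non-basic medium; the new C10 carbinol centre is not controlled and need not be.

**Step 11**
Reactants: 13 diol
Product: 14 10-iodo-9β-alcohol (C10 epimers)
Conditions: I2, PPh3, imidazole, CH2Cl2, 0 °C → rt
Reagents that add atoms: iodine, II
Why: Appel iodination (SN2) selects the unhindered side-chain carbinol, because the C9 carbinol next to quaternary C4 cannot be displaced and is returned on work-up.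

**Step 12**
Reactants: 14 iodo alcohol
Product: 15 iodo keto mesylate: 4α-(4-iodopentyl)-4β-methyl-5β-mesyloxy-6α-TBSO-7β-isopropenylcyclohexan-9-one
Conditions: Dess–Martin periodinane, CH2Cl2, rt
Reagents that add atoms: none
Why: Dess–Martin oxidation is neutral, so the 1,3-hydroxy mesylate is never deprotonated, and it tolerates the secondary iodide; the product cannot lose mesylate by E1cB since C4 bears no hydrogen.

**Step 13**
Reactants: 15 iodo keto mesylate
Product: 18 (4E,6R,7S,10R)-6-TBSO-7-isopropenyl-4,10-dimethylcyclodec-4-en-9-one, via C10 organosamarium 16 (not isolated), via cis-decalin samarium alkoxide 17 (not isolated)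
Conditions: SmI2 (slight excess over 2 equiv), NiI2 (cat.), THF, 0 °C → rt, slow addition of 15
Reagents that add atoms: none
Why: Two electron transfers from SmI2 cleave the C–I bond and give the configurationally labile organosamarium 16, so both iodide epimers converge. It adds to the C9 carbonyl in a 6-exo closure of ring B (intramolecular samarium Barbier reaction) through a chair in which attack is axial, away from the axial C4 methyl, the bulky O–Sm group turns equatorial and the C10 methyl sits equatorial; this gives the cis-fused alkoxide 17 and corresponds to 10R. In 17 the C4–C9 bond is antiperiplanar to the equatorial C5–OMs bond, so the alkoxide expels mesylate in a concerted Grob fragmentation and the ten-membered ring arises by cleavage of the shared decalin bond, not by end-to-end closure. Because the C3 chain on C4 is equatorial and therefore anti to C6, the new C4=C5 alkene must be E. The closest known reaction is the sequential SmI2 Barbier cyclisation/Grob fragmentation of iodoalkyl keto mesylates to eight- to ten-membered carbocycles, the secondary iodide being the demanding variation. The step needs C–I reduction ahead of ketone reduction (nickel catalysis, no HMPA or proton source, little excess SmI2, which also spares 18 from transannular ketyl–olefin coupling), and the substrate secures the rest: quaternary C4 blocks elimination and the unoxygenated C8 offers no α-C–O bond to cleave.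

**Step 14**
Reactants: 18 cyclodecenone
Product: 19 8α-hydroxy ketone (8R)
Conditions: KHMDS, THF, −78 °C; then 2-(phenylsulfonyl)-3-phenyloxaziridine
Reagents that add atoms: 2-(phenylsulfonyl)-3-phenyloxaziridine, O=S(=O)(c1ccccc1)N1OC1c1ccccc1
Why: Kinetic enolisation and Davis oxidation: in the decalin-like crown left by the fragmentation the outward C8–H is aligned with the carbonyl π system whereas C10–H is not, so C8 should be deprotonated, and the oxaziridine can reach only the peripheral lobe of the enolate, placing O8 pseudoequatorial and trans to the isopropenyl group.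

**Step 15**
Reactants: 19 8α-hydroxy ketone; 20 angelic acid
Product: 22 8α-angelate, via angeloyl trichlorobenzoyl anhydride 21 (not isolated)
Conditions: 2,4,6-Cl3C6H2COCl, Et3N, toluene, rt; then 19, 75 °C
Reagents that add atoms: none
Why: Yamaguchi mixed-anhydride esterification run without DMAP acylates hindered alcohols with retention at C8 and avoids the acylpyridinium pathway that isomerises angelate to tiglate.

**Step 16**
Reactants: 22 angelate
Product: 23 6α-allylic alcohol
Conditions: HF·pyridine, pyridine, THF, 0 °C → rt
Reagents that add atoms: none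
Why: Fluoride-mediated desilylation under buffered acidic conditions frees O6 before any acid-sensitive epoxide is present and does not disturb the α-acyloxy ketone.

**Step 17**
Reactants: 23 allylic alcohol
Product: 24 4α,5β-epoxy-6α-alcohol (trans-epoxide with 4R,5R)
Conditions: mCPBA, CH2Cl2, −20 → 0 °C
Reagents that add atoms: 3-chloroperbenzoic acid, O=C(OO)c1cccc(Cl)c1
Why: Henbest-type hydroxyl-directed peracid epoxidation reinforced by peripheral attack: with H6 eclipsing the C15 methyl (A1,3 strain) O6 lies on the exposed face of the strained E-alkene, so oxygen is delivered there and sets 5R, while the isopropenyl and angelate alkenes are less nucleophilic.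

**Step 18**
Reactants: 24 epoxy alcohol
Product: 25 6α,12-diol (isopropenyl methyl oxidised to CH2OH)
Conditions: SeO2 (cat.), t-BuOOH, CH2Cl2, rt
Reagents that add atoms: tert-butyl hydroperoxide, CC(C)(C)OO
Why: Catalytic SeO2/TBHP allylic oxidation (ene reaction then [2,3]-shift) attacks the only electron-rich alkene left and prefers its methyl group over the tertiary C7–H; any enal from over-oxidation is the next intermediate anyway.

**Step 19**
Reactants: 25 diol
Product: 28 4α,5β-epoxy α-methylene-γ-lactone (6α,12-olide and trans-fused), via hydroxy enal 26 (not isolated), via lactol 27 (not isolated)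
Conditions: MnO2 (activated, excess), CH2Cl2, rt
Reagents that add atoms: none
Why: MnO2 oxidative lactonisation of a 2-methylene-1,4-diol: the allylic alcohol is oxidised selectively, O6 closes on the enal (5-exo) and the allylic lactol is oxidised again, all under neutral conditions that spare the epoxide.

**Step 20**
Reactants: 28 epoxy lactone
Product: 30 4β,5β-diol (4S,5R), via 4,9-bridged hemiketal 29 (not isolated)
Conditions: HClO4 (cat.), THF–H2O, 0 °C
Reagents that add atoms: water, O
Why: Acid-catalysed opening of a trisubstituted epoxide at its tertiary carbon with inversion: the rear of C4 faces C9 across the ring, so the oxygen should be relayed by the hydrated C9 carbonyl group (carbonyl participation, as in the acid cyclisation of epoxy ketones to bicyclic ketals) to give hemiketal 29, whose opening leaves the 4β-hydroxyl and the ketone while the C5–O bond is untouched.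

**Step 21**
Reactants: 30 diol; 31 isobutyric anhydride
Product: 32 target CNP0141258.2 (4S,5R,6S,7S,8R,10R)
Conditions: DMAP (cat.), pyridine, 0 °C → rt
Reagents that add atoms: none
Why: DMAP-catalysed acylation distinguishes the secondary C5 hydroxyl from the tertiary C4 hydroxyl on steric grounds and leaves all stereocentres and the Z-angelate unchanged.

**Compound list**
1 | 5-chloropentan-2-one | CC(=O)CCCCl | starting material
2 | 2-(3-chloropropyl)-2-methyl-1,3-dioxolane | CC1(CCCCl)OCCO1 | intermediate
3 | (R)-(−)-carvone | CC1=CC[C@H](CC1=O)C(C)=C | starting material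
4 | 3-(2-methyl-1,3-dioxolan-2-yl)propylmagnesium chloride | CC1(CCC[Mg]Cl)OCCO1 | intermediate
5 | tertiary allylic alcohol (5β-OH, 5α-chain) | O[C@@]1(CCCC2(C)OCCO2)C(C)=CC[C@@H](C(C)=C)C1 | intermediate
6 | 4β,9β-epoxy alcohol | O[C@@]1(CCCC2(C)OCCO2)[C@@]3(C)O[C@H]3C[C@@H](C(C)=C)C1 | intermediate
7 | 5-oxo-9β-OTES compound with quaternary C4 | O=C1C[C@H](C(C)=C)C[C@H](O[Si](CC)(CC)CC)[C@@]1(C)CCCC2(C)OCCO2 | intermediate
8 | 6α-hydroxy ketone | O=C1[C@@H](O)[C@H](C(C)=C)C[C@H](O[Si](CC)(CC)CC)[C@@]1(C)CCCC2(C)OCCO2 | intermediate
9 | 6α-OTBS ketone | O=C1[C@@H](O[Si](C)(C)C(C)(C)C)[C@H](C(C)=C)C[C@H](O[Si](CC)(CC)CC)[C@@]1(C)CCCC2(C)OCCO2 | intermediate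
10 | 5β-alcohol | O[C@@H]1[C@@H](O[Si](C)(C)C(C)(C)C)[C@H](C(C)=C)C[C@H](O[Si](CC)(CC)CC)[C@@]1(C)CCCC2(C)OCCO2 | intermediate
11 | 5β-mesylate | CS(=O)(=O)O[C@@H]1[C@@H](O[Si](C)(C)C(C)(C)C)[C@H](C(C)=C)C[C@H](O[Si](CC)(CC)CC)[C@@]1(C)CCCC2(C)OCCO2 | intermediate
12 | 9β-hydroxy methyl ketone | CS(=O)(=O)O[C@@H]1[C@@H](O[Si](C)(C)C(C)(C)C)[C@H](C(C)=C)C[C@H](O)[C@@]1(C)CCCC(C)=O | intermediate
13 | 9β,10-diol (C10 epimers) | CS(=O)(=O)O[C@@H]1[C@@H](O[Si](C)(C)C(C)(C)C)[C@H](C(C)=C)C[C@H](O)[C@@]1(C)CCCC(C)O | intermediate
14 | 10-iodo-9β-alcohol (C10 epimers) | CS(=O)(=O)O[C@@H]1[C@@H](O[Si](C)(C)C(C)(C)C)[C@H](C(C)=C)C[C@H](O)[C@@]1(C)CCCC(C)I | intermediate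
15 | iodo keto mesylate (key-step precursor, C10 epimers) | CS(=O)(=O)O[C@@H]1[C@@H](O[Si](C)(C)C(C)(C)C)[C@H](C(C)=C)CC(=O)[C@@]1(C)CCCC(C)I | intermediate
16 | C10 organosamarium | CS(=O)(=O)O[C@@H]1[C@@H](O[Si](C)(C)C(C)(C)C)[C@H](C(C)=C)CC(=O)[C@@]1(C)CCCC(C)[Sm](I)I | intermediate
17 | cis-decalin samarium alkoxide | C[C@@H]1CCC[C@@]2(C)[C@H](OS(C)(=O)=O)[C@@H](O[Si](C)(C)C(C)(C)C)[C@H](C(C)=C)C[C@@]12O[Sm](I)I | intermediate
18 | (4E,6R,7S,10R)-cyclodec-4-en-9-one (key-step product) | CC(C)(C)[Si](C)(C)O[C@@H]1/C=C(C)/CCC[C@@H](C)C(=O)C[C@H]1C(C)=C | intermediate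
19 | 8α-hydroxy ketone | CC(C)(C)[Si](C)(C)O[C@@H]1/C=C(C)/CCC[C@@H](C)C(=O)[C@H](O)[C@H]1C(C)=C | intermediate
20 | angelic acid, (Z)-2-methylbut-2-enoic acid | C/C=C(/C)C(=O)O | starting material
21 | angeloyl 2,4,6-trichlorobenzoyl anhydride | C/C=C(/C)C(=O)OC(=O)c1c(Cl)cc(Cl)cc1Cl | intermediate
22 | 8α-angelate | CC(C)(C)[Si](C)(C)O[C@@H]1/C=C(C)/CCC[C@@H](C)C(=O)[C@H](OC(=O)/C(C)=C\C)[C@H]1C(C)=C | intermediate
23 | 6α-allylic alcohol | O[C@@H]1/C=C(C)/CCC[C@@H](C)C(=O)[C@H](OC(=O)/C(C)=C\C)[C@H]1C(C)=C | intermediate
24 | 4α,5β-epoxy-6α-alcohol | O[C@@H]1[C@H]2O[C@]2(C)CCC[C@@H](C)C(=O)[C@H](OC(=O)/C(C)=C\C)[C@H]1C(C)=C | intermediate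
25 | 6α,12-diol | O[C@@H]1[C@H]2O[C@]2(C)CCC[C@@H](C)C(=O)[C@H](OC(=O)/C(C)=C\C)[C@H]1C(CO)=C | intermediate
26 | hydroxy enal | O[C@@H]1[C@H]2O[C@]2(C)CCC[C@@H](C)C(=O)[C@H](OC(=O)/C(C)=C\C)[C@H]1C(C=O)=C | intermediate
27 | lactol (C12 undefined) | C=C1C(O)O[C@H]2[C@H]1[C@@H](OC(=O)/C(C)=C\C)C(=O)[C@H](C)CCC[C@@]3(C)O[C@H]23 | intermediate
28 | 4α,5β-epoxy α-methylene-γ-lactone | C=C1C(=O)O[C@H]2[C@H]1[C@@H](OC(=O)/C(C)=C\C)C(=O)[C@H](C)CCC[C@@]3(C)O[C@H]23 | intermediate
29 | 4,9-bridged hemiketal | C=C1C(=O)O[C@H]2[C@H]1[C@@H](OC(=O)/C(C)=C\C)[C@@]3(O)[C@H](C)CCC[C@](C)(O3)[C@@H]2O | intermediate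
30 | 4β,5β-diol | C=C1C(=O)O[C@H]2[C@H]1[C@@H](OC(=O)/C(C)=C\C)C(=O)[C@H](C)CCC[C@](C)(O)[C@@H]2O | intermediate
31 | isobutyric anhydride | CC(C)C(=O)OC(=O)C(C)C | starting material
32 | CNP0141258.2 | C=C1C(=O)O[C@H]2[C@H]1[C@@H](OC(=O)/C(C)=C\C)C(=O)[C@H](C)CCC[C@](C)(O)[C@@H]2OC(=O)C(C)C | target

**Step count**
Total steps: 21.
Longest linear sequence: 21 steps from 1 (20 from carvone 3).

**Steps most likely to fail**

*Step 13.* The secondary C10 radical or organosamarium may be quenched by hydrogen abstraction before it reaches C9. Ketyl formation at C9 may compete. A trans-fused closure of ring B would erode the C10 selectivity.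

The fallback sets out from 12 and returns at 18.
- Dess–Martin oxidation of 12 would give the diketone mesylate F1.
- SmI2 in THF would then join C9 and C10 by intramolecular ketyl (pinacol) coupling, a closure that needs no secondary alkylsamarium. The samarium diolate would fragment in the same Grob sense to the 10-hydroxy cyclodecenone F2.
- More SmI2 with methanol would cleave the tertiary α-hydroxyl reductively, as is known for α-oxygenated ketones. Protonation of the samarium enolate would give 18.

*Step 20.* The rear of C4 is shielded by the ring. Ionisation may therefore end in elimination to allylic alcohols, in opening with retention, or in transannular ketalisation of the freed diol with C9.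

The fallback avoids any rear-side attack. It sets out from 19 and returns at 30.
- Thiyl-radical isomerisation (PhSSPh cat., hν), done before the angelate is present, would relax the strained E-alkene to the (4Z)-hydroxy ketone F3.
- Esterification as in step 15 would give the (4Z)-angelate F4.
- Desilylation as in step 16 would give the (4Z)-allylic alcohol F5.
- Hydroxyl-directed syn-dihydroxylation with OsO4·TMEDA would act on the exposed face that also carries O6. On the Z-alkene this is the 4S,5R face, and it would give the 4β,5β,6α-triol F6.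
- SeO2/t-BuOOH would give the 12-hydroxy tetraol F7, and MnO2 lactonisation would give 30.

*Step 14.* Facial selectivity in the oxidation of the medium-ring enolate may be poor if a second ring conformer exposes the other lobe.

The fallback sets out from 18 and returns at 22. The alcohol formed on the wrong face, the 8β-hydroxy ketone F8, would be esterified with angelic acid 20 under Mitsunobu conditions (PPh3, DIAD). This inverts C8, is favoured next to a carbonyl group, and never activates the angeloyl carbonyl. Both C8 epimers are thereby funnelled into 22.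

**Further compounds**
F1 | step 13 | diketone mesylate | CS(=O)(=O)O[C@@H]1[C@@H](O[Si](C)(C)C(C)(C)C)[C@H](C(C)=C)CC(=O)[C@@]1(C)CCCC(C)=O
F2 | step 13 | 10-hydroxy cyclodecenone (C10 undefined) | CC(C)(C)[Si](C)(C)O[C@@H]1/C=C(C)/CCCC(C)(O)C(=O)C[C@H]1C(C)=C
F3 | step 20 | (4Z)-hydroxy ketone | CC(C)(C)[Si](C)(C)O[C@@H]1/C=C(C)\CCC[C@@H](C)C(=O)[C@H](O)[C@H]1C(C)=C
F4 | step 20 | (4Z)-angelate | CC(C)(C)[Si](C)(C)O[C@@H]1/C=C(C)\CCC[C@@H](C)C(=O)[C@H](OC(=O)/C(C)=C\C)[C@H]1C(C)=C
F5 | step 20 | (4Z)-allylic alcohol | O[C@@H]1/C=C(C)\CCC[C@@H](C)C(=O)[C@H](OC(=O)/C(C)=C\C)[C@H]1C(C)=C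
F6 | step 20 | 4β,5β,6α-triol | O[C@@H]1[C@@H](O)[C@@](C)(O)CCC[C@@H](C)C(=O)[C@H](OC(=O)/C(C)=C\C)[C@H]1C(C)=C
F7 | step 20 | 12-hydroxy tetraol | O[C@@H]1[C@@H](O)[C@@](C)(O)CCC[C@@H](C)C(=O)[C@H](OC(=O)/C(C)=C\C)[C@H]1C(CO)=C
F8 | step 14 | 8β-hydroxy ketone | CC(C)(C)[Si](C)(C)O[C@@H]1/C=C(C)/CCC[C@@H](C)C(=O)[C@@H](O)[C@H]1C(C)=C
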